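# Synthesis plan for CNP0192765.0: dioxin closure by double SNAr on a trifluoroisophthalaldehyde linchpin

Rings are lettered A to H from the 3,5-dihydroxyphenoxy end. Ring atoms are numbered as follows:
- B1 carries the A–O ether, B5 the bond to ring C, B6 the furan oxygen.
- C1 carries the furan oxygen, C3 the hydroxyl, C4 and C5 the dioxin oxygens, C6 the bond to ring B.
- D1 and D6 carry the dioxin oxygens, D2 and D4 hydroxyls, D5 the ether to ring E.
- E1 carries the ether to D, E6 the bond to F1; F6 carries the ether to G1; G6 carries the ether to H1.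

## The problem

The target is a fucofuroeckol-type phlorotannin: eight oxygenated benzene rings with sixteen free hydroxyls, joined by an aryl ether (A–O–B), a furan (B/C), a 1,4-dioxin (C/D), a second aryl ether (D–O–E), one aryl–aryl bond (E–F) and two more aryl ethers (F–O–G, G–O–H). There is no stereocentre, and the only conceivable stereo element, the tetra-ortho-oxygenated E–F axis, is left undefined by the structure, so nothing has to be controlled or relayed and the whole difficulty is regiochemical. Every ring is a phloroglucinol or a 1,2,3,5-tetraoxygenated benzene whose remaining C–H positions are all strongly and almost equally activated, so bonds cannot be placed late by electrophilic or oxidative chemistry and each oxygen and each aryl carbon has to arrive at a site fixed by a building block. The crowded ethers are the real obstacles: ring D carries five oxygens, three of them contiguous (D5, D6, D1), and G1 and B1 are ether carbons flanked on both sides. The free polyphenol is air-sensitive and its E–F 2,2'-dihydroxybiaryl can cyclodehydrate under hot acid, so the hydroxyls travel as methyl ethers or as formyl groups and are freed only at the end. The feature that opens the molecule is ring D: the oxygens on D5, D6 and D1 are flanked by hydroxyls on D4 and D2, meta to each other across D3–H, which is the pattern of a 4,5,6-trisubstituted isophthalaldehyde after Dakin oxidation, and its two formyl groups activate D1 and D5 by conjugation and D6 inductively for the arrival of oxygen. The C4/C5 dioxin oxygens form a catechol whose para position (C1) must become the furan oxygen, so an ester there can both tell the two catechol oxygens apart and serve as a latent phenol.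

## Retrosynthesis

**Target 39 to permethyl ether 38.** The sixteen O–methyl bonds are cut last. Methyl ethers are the only protection that survives every step below (organolithium, copper, palladium, peroxide, hydride), and 38 is a stable, chromatographable compound. The forward step must cleave alkyl–oxygen bonds only and leave five diaryl ethers, the furan and the dioxin intact.

**38 to bromo diaryl ether 37, then to phenol 30 and iodide 36.** The furan is cut at the C6–B5 carbon–carbon bond and then at the C1–O–B6 ether. Cutting the carbon–carbon bond first leaves an intramolecular arylation, which tolerates the two flanking oxygens on each carbon far better than an intermolecular tetra-ortho biaryl coupling would. The halogen must sit on C6 of ring C, because ring C has two C–H bonds ortho to C1–O whereas ring B, with B1 blocked by the ring A ether, has only one. The forward steps are a copper-catalysed ether synthesis that uses the iodide of 36 and spares the bromide of 30, then a palladium-catalysed ring closure.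

**36 to 35, 33, then 5-iodovanillin 31 and boronic acid 32.** 5-Iodovanillin already has the ring B pattern: iodine where the furan oxygen goes, the hydroxyl where ring A is attached, methoxyl, and a formyl group as the latent fourth oxygen. Only the A–O–B1 bond is made, by Chan–Lam arylation of the flanked, acidic phenol. Dakin oxidation and methylation finish the piece.

**30 to 28, 27 and ester 26.** The C1 hydroxyl is traced back through formyl and hydroxymethyl to a methyl ester. The ester is chosen over an aldehyde because it must stay inert while the ring D and ring G aldehydes are oxidised, and it is needed earlier as the control element of the key step. This costs three routine steps.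

**26 to 25 and tri-aldehyde 23.** The three methoxyls on D2, D4 and G4 are traced back to formyl groups, so that one Dakin oxidation and one methylation serve both rings. Every formyl group has an ortho or para oxygen, which the Dakin step requires.

**23 to E–F–G–H phenol 22 and bromo tricycle 9.** The D5–O–E1 ether is cut. The carbon is the last fluoride of the ring D linchpin, ortho and para to formyl groups. The forward SNAr should run near room temperature, which matters because the dioxin C–O bonds of 9 are activated by the same formyl groups.

**9 to tricycle 8.** The C6 bromine is introduced at the only stage where ring C is the sole nucleophilic ring: ring D of 8 is deactivated by two formyl groups and fluorine, and no phloroglucinol ring is yet attached. Bromination before the key step would put a halogen beside the attacking oxygen and undo its control; bromination later would strike rings D to H.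

**8 to gallate 6 and trifluoro dialdehyde 5 (key disconnection).** Both C–O bonds from ring C to ring D are cut at once. The alternatives, an Ullmann closure of a halo-phenol or oxidative phenol coupling, offer no handle on a penta-oxygenated ring. Here two simple benzenes give the tricycle with all five ring D oxygens placed or latent. The forward reaction must deliver the oxygen meta to the ester to the activated carbon first; since 5 is symmetric, that single choice fixes the regiochemistry.

**5 to acetal 2 and 2,3,4-trifluorobenzaldehyde 1.** The second formyl group is cut; the forward step is fluorine-directed lithiation and formylation.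

**22 to biphenol 14 and fluoro aldehyde 21.** The F6–O–G1 ether is cut with ring G as the electrophile, since G1 is para to the latent G4 oxygen. A symmetric biphenol avoids any late tetra-ortho biaryl coupling; the forward step must stop at monoarylation.

**21 to iodide 18 and 2,4,6-trimethoxyphenol 19; 18 to 16 and 4-fluoro-3-methoxybenzaldehyde 15.** The G6–O–H1 ether cannot be made by SNAr because G6 is meta to the formyl group. It is made by copper catalysis on the acetal, where the fluoride is not activated, after fluorine-directed lithiation and iodination fix the site.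

**14 to 13, 11 and 3,5-dimethoxyphenol 10.** The E–F bond is cut symmetrically, so that two molecules of the same arene 11 supply rings E and F. The forward steps are ortho-lithiation between the methoxymethyl ether and a methoxyl, oxidative homocoupling of two molecules of the aryllithium, and acetal cleavage.

## Roads not taken

**Alternative 1:** the furan is the centrepiece. The bromo diaryl ether A1, which already contains the dioxin and carries a benzyl ether on D5, is closed to the pentacyclic core A2 by Pd(OAc)2 with PCy3·HBF4, K2CO3 and pivalic acid. The palladium inserts into the ring C carbon–bromine bond and arylates the single ortho C–H of ring B.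
- Merits: the regiochemistry is unambiguous, the union of the A–B and C–D halves is convergent, and the reaction type is reliable. This closure is good enough that the chosen route uses the same reaction type as a supporting step (step 22, on 37).
- Weak points: as a strategy it presupposes the dioxin and the five-oxygen ring D without saying how they arise. Its benzyl ether on D5 means the D–O–E bond must later be made from a phenol flanked by a methoxyl and a dioxin oxygen and an unactivated ring E halide, a doubly hindered copper coupling, after an extra debenzylation.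
- Comparison: for the furan the two plans are equal. The chosen plan adds a construction of ring D in which the same formyl groups that become hydroxyls also activate the D5 carbon for the ring E oxygen.

**Alternative 2:** the E–F bond is the centrepiece. The methylene-bridged bis(aryl ether) A3 is oxidised with PhI(OCOCF3)2 and BF3·OEt2 (or MoCl5) to the dibenzodioxepine A4, whose acetal hydrolysis would give 14.
- Merits: the tether enforces ortho–ortho coupling, no organolithium is needed, and the sequence is as short as steps 5 to 7. For the biphenol alone it is at least as good, and it avoids the site question of the lithiation in step 6.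
- Weak points: the electron-rich product is more easily oxidised than its precursor; intermolecular coupling at the carbon between the two methoxyls competes; and the seven-membered acetal needs acid on a biphenol that can cyclodehydrate. Above all it spends the decisive step on the easiest bond and leaves the dioxin and the flanked ethers unsolved.
- Comparison: the chosen plan reaches 14 in the same number of steps under mild acid, and places its key step on the ring that has no other solution.

**Alternative 3:** ring G is the centrepiece. The complex (cyclopentadienyl)(1,2-dichloro-3,5-dimethoxybenzene)ruthenium hexafluorophosphate A5 takes the phenoxide of 19 and then the ring F phenoxide of the mono-benzylated biphenol A6 in one pot (K2CO3), giving the complexed E–F–G–H chain A7.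
- Merits: both ring G ethers form near room temperature without a latent aldehyde and without copper. For ring G this is shorter than steps 8 to 11 and avoids the hindered SNAr of step 11; in that respect it is the better road.
- Weak points: ruthenium is stoichiometric and must be removed by photolysis. Both chlorides are activated by the metal to a similar degree, so which phenoxide ends on which carbon rests on order of addition alone. A6 needs a desymmetrising benzylation and later debenzylation. The dioxin is untouched.
- Comparison: the chosen plan fixes the ring G sites by construction (iodine at G6, fluorine at G1 in 18), uses no precious metal in quantity, and lets one Dakin and one methylation serve rings D and G together.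

Key step: step 3

## Route

Assumptions:
- The structure defines no stereocentre and leaves the E–F axis unspecified, so the target is treated as achiral or racemic about that axis.
- Compounds 1, 6, 10, 15, 19, 31 and 32 are taken as purchasable.

Step 1
Reactants: 1 2,3,4-trifluorobenzaldehyde
Product: 2 1-(dimethoxymethyl)-2,3,4-trifluorobenzene
Conditions: HC(OMe)3, TsOH·H2O (cat.), MeOH, rt
Reagents that add atoms: trimethyl orthoformate, COC(OC)OC; methanol, CO
Why: Acid-catalysed acetalisation with the orthoformate as water scavenger; the acetal shields the aldehyde from the lithium amide of step 2.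

Step 2
Reactants: 2 1-(dimethoxymethyl)-2,3,4-trifluorobenzene
Product: 5 4,5,6-trifluorobenzene-1,3-dicarbaldehyde, via aryllithium 3 (not isolated), via acetal aldehyde 4 (not isolated)
Conditions: LiN(i-Pr)2, THF, −78 °C; DMF, −78 °C; 2 M HCl, THF, rt
Reagents that add atoms: N,N-dimethylformamide, CN(C)C=O; water, O
Why: Acidity-controlled ortho-lithiation at the only ring hydrogen next to fluorine, formylation of the aryllithium with DMF, and hydrolysis of the dimethyl acetal in the acidic work-up; the low temperature keeps the ortho-fluoro aryllithium from losing LiF.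

Step 3
Reactants: 6 methyl 3,4-dihydroxy-5-methoxybenzoate; 5 4,5,6-trifluorobenzene-1,3-dicarbaldehyde
Product: 8 methyl 6-fluoro-7,9-diformyl-4-methoxydibenzo[b,e][1,4]dioxine-2-carboxylate, via monoaryl ether 7 (not isolated)
Conditions: 6, NaH (2.1 equiv), DMF, 0 °C; added slowly to 5 (1.1 equiv) in DMF, −20 °C to rt; then 70 °C
Reagents that add atoms: none
Why: Two successive nucleophilic aromatic substitutions (addition–elimination) of the catechol dianion on 5; the closest known reaction type is dibenzo-1,4-dioxin formation from catechol dianions and activated ortho-difluoroarenes. The first bond forms when the more basic phenoxide, the oxygen meta to the ester, adds to C4 of 5 (equivalent to C6 by symmetry), a fluoride ortho to one formyl group and para to the other, through a Meisenheimer adduct stabilised by both carbonyls, giving 7. The second bond forms when the neighbouring phenoxide, para to the ester, displaces the central fluoride, which is meta to both formyl groups and activated only inductively; this is an intramolecular addition–elimination closing the six-membered dioxin ring and is why the mixture is warmed. The one selectivity needed is which oxygen ends beside a formyl group, and because 5 is symmetric this alone fixes the regiochemistry of the tricycle. The ester should secure it twice: kinetically, since the oxygen para to it is the conjugatively stabilised, weaker nucleophile, and thermodynamically, since any Smiles equilibration of 7 through the spiro Meisenheimer adduct favours the isomer whose free phenoxide is the ester-stabilised one. Complete dianion formation is essential, because with a carbonate base the monoanion para to the ester would attack first. Inverse addition to a slight excess of 5 keeps a second catechol from the third fluoride, which stays ortho and para to the formyl groups and is reserved for step 12. No stereocentre is formed.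

Step 4
Reactants: 8 methyl 6-fluoro-7,9-diformyl-4-methoxydibenzo[b,e][1,4]dioxine-2-carboxylate
Product: 9 methyl 1-bromo-6-fluoro-7,9-diformyl-4-methoxydibenzo[b,e][1,4]dioxine-2-carboxylate
Conditions: NBS (1.05 equiv), TFA–CH2Cl2, 0 °C to rt
Reagents that add atoms: N-bromosuccinimide, O=C1CCC(=O)N1Br
Why: Electrophilic aromatic bromination; ring C is the only ring of 8 that is not deactivated, and its methoxyl is the dominant donor because both dioxin oxygens are shared with the bis-formyl fluoro ring, so substitution should go para to the methoxyl (the future C6), as in the bromination of 3-methoxybenzoates.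

Step 5
Reactants: 10 3,5-dimethoxyphenol
Product: 11 1,3-dimethoxy-5-(methoxymethoxy)benzene
Conditions: NaH, THF–DMF, 0 °C; MOMCl, 0 °C to rt
Reagents that add atoms: chloromethyl methyl ether, COCCl
Why: Williamson alkylation of the phenoxide; the methoxymethyl ether is the stronger directing group needed in step 6 and is removable under mild acid.

Step 6
Reactants: 11 1,3-dimethoxy-5-(methoxymethoxy)benzene (two molecules)
Product: 13 2,2'-bis(methoxymethoxy)-4,4',6,6'-tetramethoxy-1,1'-biphenyl, via aryllithium 12 (not isolated)
Conditions: n-BuLi (1.05 equiv), TMEDA, THF, 0 °C; anhydrous CuCl2 (1.1 equiv), −78 °C to rt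
Reagents that add atoms: second molecule of 11, 1,3-dimethoxy-5-(methoxymethoxy)benzene, COCOc1cc(OC)cc(OC)c1
Why: Directed ortho-metalation between the chelating acetal oxygen and a methoxyl gives 12, and divalent copper then joins two molecules of 12 at their lithiated carbons by oxidative homocoupling, a standard route to symmetric tetra-ortho-alkoxy biaryls; both halves of 13 therefore come from 11.

Step 7
Reactants: 13 2,2'-bis(methoxymethoxy)-4,4',6,6'-tetramethoxy-1,1'-biphenyl
Product: 14 4,4',6,6'-tetramethoxy-[1,1'-biphenyl]-2,2'-diol
Conditions: 3 M HCl, MeOH–THF, rt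
Reagents that add atoms: none
Why: Acid-catalysed acetal exchange with methanol frees both phenols at room temperature, well below the conditions under which the biphenol could cyclodehydrate.

Step 8
Reactants: 15 4-fluoro-3-methoxybenzaldehyde
Product: 16 4-(dimethoxymethyl)-1-fluoro-2-methoxybenzene
Conditions: HC(OMe)3, TsOH·H2O (cat.), MeOH, rt
Reagents that add atoms: trimethyl orthoformate, COC(OC)OC; methanol, CO
Why: Acetalisation as in step 1; it protects the aldehyde from butyllithium and switches off the SNAr reactivity of the para fluoride until step 11.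

Step 9
Reactants: 16 4-(dimethoxymethyl)-1-fluoro-2-methoxybenzene
Product: 18 5-(dimethoxymethyl)-2-fluoro-1-iodo-3-methoxybenzene, via aryllithium 17 (not isolated)
Conditions: n-BuLi, PMDTA, THF, −78 °C; I2, −78 °C to rt
Reagents that add atoms: iodine, II
Why: Metalation of a 2-fluoroanisole unit under acidity control (triamine-complexed butyllithium) should take place next to fluorine and not between the methoxyl and the acetal; iodine traps the aryllithium.

Step 10
Reactants: 18 5-(dimethoxymethyl)-2-fluoro-1-iodo-3-methoxybenzene; 19 2,4,6-trimethoxyphenol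
Product: 21 4-fluoro-3-methoxy-5-(2,4,6-trimethoxyphenoxy)benzaldehyde, via diaryl ether acetal 20 (not isolated)
Conditions: CuI (10 mol %), picolinic acid (20 mol %), K3PO4, DMSO, 90 °C, argon; then 1 M HCl, THF, rt
Reagents that add atoms: water, O
Why: Ullmann-type ether synthesis catalysed by monovalent copper with picolinic acid, a system suited to 2,6-disubstituted phenols; with the aldehyde masked the fluoride is inert, and the acidic work-up then releases the formyl group.

Step 11
Reactants: 14 4,4',6,6'-tetramethoxy-[1,1'-biphenyl]-2,2'-diol; 21 4-fluoro-3-methoxy-5-(2,4,6-trimethoxyphenoxy)benzaldehyde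
Product: 22 4-{[2'-hydroxy-4,4',6,6'-tetramethoxy-(1,1'-biphenyl)-2-yl]oxy}-3-methoxy-5-(2,4,6-trimethoxyphenoxy)benzaldehyde
Conditions: 14 (3 equiv), Cs2CO3 (1 equiv per 14), DMSO, 110 °C
Reagents that add atoms: none
Why: SNAr at a fluoride para to formyl; the hydrogen-bonded monoanion of 14 forms first and 14 is in excess, which should hold the reaction at monoarylation, and unreacted 14 is recovered.

Step 12
Reactants: 22 E–F–G–H phenol; 9 methyl 1-bromo-6-fluoro-7,9-diformyl-4-methoxydibenzo[b,e][1,4]dioxine-2-carboxylate
Product: 23 tri-aldehyde: the tricycle of 9 with the ring E oxygen of 22 in place of fluorine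
Conditions: Cs2CO3, DMF, rt
Reagents that add atoms: none
Why: SNAr at the last fluoride of ring D, ortho to one formyl group and para to the other, so it should proceed at room temperature, which spares the equally activated dioxin C–O bonds from ether exchange.

Step 13
Reactants: 23 tri-aldehyde
Product: 25 triphenol: 23 with hydroxyl in place of each of the three formyl groups (D2, D4, G4), via tris(formate) 24 (not isolated)
Conditions: 30% H2O2, (PhSe)2 (10 mol %), CH2Cl2, rt; then K2CO3 (cat.), MeOH, rt, argon
Reagents that add atoms: hydrogen peroxide, OO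
Why: Dakin-type Baeyer–Villiger oxidation by the perseleninic acid formed from (PhSe)2 and H2O2; each formyl group has an ortho or para oxygen so aryl migration should win, and this oxidant is gentler on methoxyarenes than a percarboxylic acid; methanolysis cleaves the formates.

Step 14
Reactants: 25 triphenol
Product: 26 permethyl bromo ester: 25 with the three new hydroxyls as methyl ethers
Conditions: MeI, K2CO3, DMF, rt
Reagents that add atoms: iodomethane, CI
Why: Williamson methylation of the three phenols, carried out directly on the air-sensitive triphenol; the methyl ester and aryl bromide are inert.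

Step 15
Reactants: 26 permethyl bromo ester
Product: 27 benzylic alcohol: 26 with CH2OH in place of CO2Me
Conditions: i-Bu2AlH (3 equiv), CH2Cl2, −78 to 0 °C; aqueous potassium sodium tartrate work-up
Reagents that add atoms: none
Why: Hydride reduction of the only carbonyl group left; aryl bromide and aryl ethers do not react.

Step 16
Reactants: 27 benzylic alcohol
Product: 28 ring C aldehyde: 27 with CHO in place of CH2OH
Conditions: activated MnO2 (excess), CH2Cl2, rt
Reagents that add atoms: none
Why: Selective oxidation of a benzylic alcohol; the reagent leaves methoxyarenes untouched.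

Step 17
Reactants: 28 ring C aldehyde
Product: 30 ring C phenol: 28 with OH in place of CHO, via aryl formate 29 (not isolated)
Conditions: 30% H2O2, (PhSe)2 (10 mol %), CH2Cl2, rt; then K2CO3 (cat.), MeOH, rt, argon
Reagents that add atoms: hydrogen peroxide, OO
Why: Dakin oxidation as in step 13; the formyl group is para to the C4 dioxin oxygen, which should secure aryl migration, and methanolysis frees the phenol that becomes the furan oxygen.

Step 18
Reactants: 31 4-hydroxy-3-iodo-5-methoxybenzaldehyde (5-iodovanillin); 32 (3,5-dimethoxyphenyl)boronic acid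
Product: 33 4-(3,5-dimethoxyphenoxy)-3-iodo-5-methoxybenzaldehyde
Conditions: Cu(OAc)2 (1 equiv), pyridine, 4 Å molecular sieves, CH2Cl2, air, rt
Reagents that add atoms: none
Why: Chan–Lam O-arylation, which accepts acidic, doubly ortho-substituted phenols such as 2,6-dihalophenols and leaves the aryl iodide untouched at room temperature.

Step 19
Reactants: 33 4-(3,5-dimethoxyphenoxy)-3-iodo-5-methoxybenzaldehyde
Product: 35 4-(3,5-dimethoxyphenoxy)-3-iodo-5-methoxyphenol, via aryl formate 34 (not isolated)
Conditions: 30% H2O2, (PhSe)2 (10 mol %), CH2Cl2, rt; then K2CO3 (cat.), MeOH, rt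
Reagents that add atoms: hydrogen peroxide, OO
Why: Dakin oxidation of a para-aryloxy benzaldehyde; the aryl iodide should survive these acid-free conditions.

Step 20
Reactants: 35 4-(3,5-dimethoxyphenoxy)-3-iodo-5-methoxyphenol
Product: 36 2-(3,5-dimethoxyphenoxy)-1-iodo-3,5-dimethoxybenzene
Conditions: MeI, K2CO3, acetone, reflux
Reagents that add atoms: iodomethane, CI
Why: Williamson methylation completes the A–B unit with iodine at B6 and a single free ortho position, B5.

Step 21
Reactants: 30 ring C phenol; 36 2-(3,5-dimethoxyphenoxy)-1-iodo-3,5-dimethoxybenzene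
Product: 37 bromo diaryl ether: 30 with its hydroxyl oxygen bound to B6 of the A–B unit
Conditions: CuI (20 mol %), picolinic acid (40 mol %), K3PO4, DMSO, 90 °C, argon
Reagents that add atoms: none
Why: Ullmann-type ether synthesis as in step 10; the aryl iodide of 36 should react in preference to the doubly flanked, electron-rich aryl bromide of 30.

Step 22
Reactants: 37 bromo diaryl ether
Product: 38 hexadeca-O-methyl ether of the target
Conditions: Pd(OAc)2 (10 mol %), PCy3·HBF4 (20 mol %), K2CO3, PivOH (30 mol %), DMA, 130 °C
Reagents that add atoms: none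
Why: Intramolecular direct arylation: zerovalent palladium inserts into the C6–Br bond, pivalate-assisted concerted metalation–deprotonation takes the only C–H ortho to the ether oxygen on ring B (B5), and reductive elimination closes the five-membered furan ring.

Step 23
Reactants: 38 hexadeca-O-methyl ether of the target
Product: 39 CNP0192765.0
Conditions: BBr3 (excess), CH2Cl2, −78 °C to rt; MeOH then water at 0 °C, argon
Reagents that add atoms: none
Why: Lewis-acid cleavage of all sixteen aryl methyl ethers by BBr3; diaryl ether, furan and dioxin C–O bonds are inert to it, and the cold quench limits exposure of the E–F biphenol to acid.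

## Compound list

1 | 2,3,4-trifluorobenzaldehyde | O=Cc1ccc(F)c(F)c1F | starting material
2 | 1-(dimethoxymethyl)-2,3,4-trifluorobenzene | COC(OC)c1ccc(F)c(F)c1F | intermediate
3 | [5-(dimethoxymethyl)-2,3,4-trifluorophenyl]lithium; not isolated | COC(OC)c1cc([Li])c(F)c(F)c1F | intermediate
4 | 5-(dimethoxymethyl)-2,3,4-trifluorobenzaldehyde; not isolated | COC(OC)c1cc(C=O)c(F)c(F)c1F | intermediate
5 | 4,5,6-trifluorobenzene-1,3-dicarbaldehyde (4,5,6-trifluoroisophthalaldehyde) | O=Cc1cc(C=O)c(F)c(F)c1F | intermediate
6 | methyl 3,4-dihydroxy-5-methoxybenzoate | COC(=O)c1cc(O)c(O)c(OC)c1 | starting material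
7 | methyl 3-(2,3-difluoro-4,6-diformylphenoxy)-4-hydroxy-5-methoxybenzoate (present as its sodium phenoxide); not isolated | COC(=O)c1cc(OC)c(O)c(Oc2c(C=O)cc(C=O)c(F)c2F)c1 | intermediate
8 | methyl 6-fluoro-7,9-diformyl-4-methoxydibenzo[b,e][1,4]dioxine-2-carboxylate | COC(=O)c1cc(OC)c2c(c1)Oc1c(C=O)cc(C=O)c(F)c1O2 | intermediate
9 | methyl 1-bromo-6-fluoro-7,9-diformyl-4-methoxydibenzo[b,e][1,4]dioxine-2-carboxylate | COC(=O)c1cc(OC)c2c(c1Br)Oc1c(C=O)cc(C=O)c(F)c1O2 | intermediate
10 | 3,5-dimethoxyphenol | COc1cc(O)cc(OC)c1 | starting material
11 | 1,3-dimethoxy-5-(methoxymethoxy)benzene | COCOc1cc(OC)cc(OC)c1 | intermediate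
12 | [2,4-dimethoxy-6-(methoxymethoxy)phenyl]lithium; not isolated | COCOc1cc(OC)cc(OC)c1[Li] | intermediate
13 | 2,2'-bis(methoxymethoxy)-4,4',6,6'-tetramethoxy-1,1'-biphenyl | COCOc1cc(OC)cc(OC)c1-c1c(OC)cc(OC)cc1OCOC | intermediate
14 | 4,4',6,6'-tetramethoxy-[1,1'-biphenyl]-2,2'-diol (E–F biphenol) | COc1cc(O)c(-c2c(O)cc(OC)cc2OC)c(OC)c1 | intermediate
15 | 4-fluoro-3-methoxybenzaldehyde | COc1cc(C=O)ccc1F | starting material
16 | 4-(dimethoxymethyl)-1-fluoro-2-methoxybenzene | COc1cc(C(OC)OC)ccc1F | intermediate
17 | [5-(dimethoxymethyl)-2-fluoro-3-methoxyphenyl]lithium; not isolated | COc1cc(C(OC)OC)cc([Li])c1F | intermediate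
18 | 5-(dimethoxymethyl)-2-fluoro-1-iodo-3-methoxybenzene | COc1cc(C(OC)OC)cc(I)c1F | intermediate
19 | 2,4,6-trimethoxyphenol | COc1cc(OC)c(O)c(OC)c1 | starting material
20 | 2-[5-(dimethoxymethyl)-2-fluoro-3-methoxyphenoxy]-1,3,5-trimethoxybenzene; not isolated | COc1cc(OC)c(Oc2cc(C(OC)OC)cc(OC)c2F)c(OC)c1 | intermediate
21 | 4-fluoro-3-methoxy-5-(2,4,6-trimethoxyphenoxy)benzaldehyde (G–H unit) | COc1cc(OC)c(Oc2cc(C=O)cc(OC)c2F)c(OC)c1 | intermediate
22 | 4-{[2'-hydroxy-4,4',6,6'-tetramethoxy-(1,1'-biphenyl)-2-yl]oxy}-3-methoxy-5-(2,4,6-trimethoxyphenoxy)benzaldehyde (E–F–G–H phenol) | Oc1cc(OC)cc(OC)c1-c1c(OC)cc(OC)cc1Oc1c(OC)cc(C=O)cc1Oc1c(OC)cc(OC)cc1OC | intermediate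
23 | methyl 1-bromo-7,9-diformyl-4-methoxy-6-{[2'-(4-formyl-2-methoxy-6-(2,4,6-trimethoxyphenoxy)phenoxy)-4,4',6,6'-tetramethoxy-(1,1'-biphenyl)-2-yl]oxy}dibenzo[b,e][1,4]dioxine-2-carboxylate | COC(=O)c1cc(OC)c2c(c1Br)Oc1c(C=O)cc(C=O)c(Oc3cc(OC)cc(OC)c3-c3c(OC)cc(OC)cc3Oc3c(OC)cc(C=O)cc3Oc3c(OC)cc(OC)cc3OC)c1O2 | intermediate
24 | tris(formate) of 25 (formyloxy groups at D2, D4 and G4); not isolated | COC(=O)c1cc(OC)c2c(c1Br)Oc1c(OC=O)cc(OC=O)c(Oc3cc(OC)cc(OC)c3-c3c(OC)cc(OC)cc3Oc3c(OC)cc(OC=O)cc3Oc3c(OC)cc(OC)cc3OC)c1O2 | intermediate
25 | methyl 1-bromo-7,9-dihydroxy-4-methoxy-6-{[2'-(4-hydroxy-2-methoxy-6-(2,4,6-trimethoxyphenoxy)phenoxy)-4,4',6,6'-tetramethoxy-(1,1'-biphenyl)-2-yl]oxy}dibenzo[b,e][1,4]dioxine-2-carboxylate | COC(=O)c1cc(OC)c2c(c1Br)Oc1c(O)cc(O)c(Oc3cc(OC)cc(OC)c3-c3c(OC)cc(OC)cc3Oc3c(OC)cc(O)cc3Oc3c(OC)cc(OC)cc3OC)c1O2 | intermediate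
26 | methyl 1-bromo-4,7,9-trimethoxy-6-{[2'-(2,4-dimethoxy-6-(2,4,6-trimethoxyphenoxy)phenoxy)-4,4',6,6'-tetramethoxy-(1,1'-biphenyl)-2-yl]oxy}dibenzo[b,e][1,4]dioxine-2-carboxylate | COC(=O)c1cc(OC)c2c(c1Br)Oc1c(OC)cc(OC)c(Oc3cc(OC)cc(OC)c3-c3c(OC)cc(OC)cc3Oc3c(OC)cc(OC)cc3Oc3c(OC)cc(OC)cc3OC)c1O2 | intermediate
27 | the 2-(hydroxymethyl) analogue of 26 | OCc1cc(OC)c2c(c1Br)Oc1c(OC)cc(OC)c(Oc3cc(OC)cc(OC)c3-c3c(OC)cc(OC)cc3Oc3c(OC)cc(OC)cc3Oc3c(OC)cc(OC)cc3OC)c1O2 | intermediate
28 | the 2-carbaldehyde analogue of 26 | O=Cc1cc(OC)c2c(c1Br)Oc1c(OC)cc(OC)c(Oc3cc(OC)cc(OC)c3-c3c(OC)cc(OC)cc3Oc3c(OC)cc(OC)cc3Oc3c(OC)cc(OC)cc3OC)c1O2 | intermediate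
29 | the 2-(formyloxy) analogue of 26; not isolated | O=COc1cc(OC)c2c(c1Br)Oc1c(OC)cc(OC)c(Oc3cc(OC)cc(OC)c3-c3c(OC)cc(OC)cc3Oc3c(OC)cc(OC)cc3Oc3c(OC)cc(OC)cc3OC)c1O2 | intermediate
30 | 1-bromo-4,7,9-trimethoxy-6-{[2'-(2,4-dimethoxy-6-(2,4,6-trimethoxyphenoxy)phenoxy)-4,4',6,6'-tetramethoxy-(1,1'-biphenyl)-2-yl]oxy}dibenzo[b,e][1,4]dioxin-2-ol (ring C phenol) | Oc1cc(OC)c2c(c1Br)Oc1c(OC)cc(OC)c(Oc3cc(OC)cc(OC)c3-c3c(OC)cc(OC)cc3Oc3c(OC)cc(OC)cc3Oc3c(OC)cc(OC)cc3OC)c1O2 | intermediate
31 | 4-hydroxy-3-iodo-5-methoxybenzaldehyde (5-iodovanillin) | COc1cc(C=O)cc(I)c1O | starting material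
32 | (3,5-dimethoxyphenyl)boronic acid | COc1cc(OC)cc(B(O)O)c1 | starting material
33 | 4-(3,5-dimethoxyphenoxy)-3-iodo-5-methoxybenzaldehyde | COc1cc(OC)cc(Oc2c(I)cc(C=O)cc2OC)c1 | intermediate
34 | 4-(3,5-dimethoxyphenoxy)-3-iodo-5-methoxyphenyl formate; not isolated | COc1cc(OC)cc(Oc2c(I)cc(OC=O)cc2OC)c1 | intermediate
35 | 4-(3,5-dimethoxyphenoxy)-3-iodo-5-methoxyphenol | COc1cc(OC)cc(Oc2c(I)cc(O)cc2OC)c1 | intermediate
36 | 2-(3,5-dimethoxyphenoxy)-1-iodo-3,5-dimethoxybenzene (A–B iodide) | COc1cc(OC)cc(Oc2c(I)cc(OC)cc2OC)c1 | intermediate
37 | 1-bromo-2-[2-(3,5-dimethoxyphenoxy)-3,5-dimethoxyphenoxy]-4,7,9-trimethoxy-6-{[2'-(2,4-dimethoxy-6-(2,4,6-trimethoxyphenoxy)phenoxy)-4,4',6,6'-tetramethoxy-(1,1'-biphenyl)-2-yl]oxy}dibenzo[b,e][1,4]dioxine | COc1cc(OC)cc(Oc2c(OC)cc(OC)cc2Oc2cc(OC)c3c(c2Br)Oc2c(OC)cc(OC)c(Oc4cc(OC)cc(OC)c4-c4c(OC)cc(OC)cc4Oc4c(OC)cc(OC)cc4Oc4c(OC)cc(OC)cc4OC)c2O3)c1 | intermediate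
38 | hexadeca-O-methyl ether of 39 (every hydroxyl of the target as a methyl ether; furan closed between B5 and C6) | COc1cc(OC)cc(Oc2c(OC)cc(OC)c3c2oc2cc(OC)c4c(c23)Oc2c(OC)cc(OC)c(Oc3cc(OC)cc(OC)c3-c3c(OC)cc(OC)cc3Oc3c(OC)cc(OC)cc3Oc3c(OC)cc(OC)cc3OC)c2O4)c1 | intermediate
39 | CNP0192765.0: benzofuro-fused dibenzo-1,4-dioxin hexadecaphenol with the 3,5-dihydroxyphenoxy group (ring A) on B1 and the E–F–G–H chain on the D5 oxygen | Oc1cc(O)cc(Oc2c(O)cc(O)c3c2oc2cc(O)c4c(c23)Oc2c(O)cc(O)c(Oc3cc(O)cc(O)c3-c3c(O)cc(O)cc3Oc3c(O)cc(O)cc3Oc3c(O)cc(O)cc3O)c2O4)c1 | target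

## Step count and least certain steps

Total: 23 steps. Longest linear sequence: 13 steps (for example 15 → 16 → 18 → 21 → 22 → 23 → 25 → 26 → 27 → 28 → 30 → 37 → 38 → 39; the branches from 1 and from 10 are equally long).

**Step 3 (key step).** The most likely failure is erosion of regiocontrol. The first substitution may go partly through the oxygen para to the ester, or the monoaryl ether may equilibrate by Smiles rearrangement and close from the minor isomer, because the ring closure at the unactivated central fluoride is slow. Oligomerisation through the third, still activated fluoride is the second risk. The fallback makes the two bonds in separate flasks with the order fixed by protection; it sets out from 6 and returns at 8. The more acidic hydroxyl para to the ester is benzylated (BnBr, KHCO3, DMF) to methyl 4-(benzyloxy)-3-hydroxy-5-methoxybenzoate F1. The single free phenol of F1 is then coupled with 5 (K2CO3, DMF, 0 °C) to methyl 4-(benzyloxy)-3-(2,3-difluoro-4,6-diformylphenoxy)-5-methoxybenzoate F2. Removal of the benzyl ether with BCl3 and pentamethylbenzene at −78 °C gives 7 as an isolated phenol, which is closed with K2CO3 in DMF at 70 °C to 8.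

**Step 4.** Bromination may lose site selectivity to the position ortho to the methoxyl, since both open positions of ring C are flanked and the preference rests only on para-methoxy against para-aryloxy activation. The fallback lets a free hydroxyl direct the halogen before the dioxin exists; it sets out from 6 and returns at 9. F1 (made from 6 as above) is brominated with NBS ortho to its free hydroxyl and para to the methoxyl, the orientation known from isovanillin, to give methyl 4-(benzyloxy)-2-bromo-3-hydroxy-5-methoxybenzoate F3. SNAr with 5 gives methyl 4-(benzyloxy)-2-bromo-3-(2,3-difluoro-4,6-diformylphenoxy)-5-methoxybenzoate F4, and BCl3 with pentamethylbenzene gives methyl 2-bromo-3-(2,3-difluoro-4,6-diformylphenoxy)-4-hydroxy-5-methoxybenzoate F5. Base-mediated ring closure of F5 (K2CO3, DMF, 70 °C) gives 9.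

**Step 11.** Substitution at a fluoride flanked by a methoxyl and a bulky aryloxy group, activated by one para formyl group only, may be so slow that forcing conditions cause double arylation of 14 or loss of the aldehyde. The fallback changes the order of bond formation so that the SNAr is done next to iodine and the ring H ether is made last; it sets out from 18 (with 14, 9 and 19) and returns at 26. 18 is hydrolysed (1 M HCl, THF) to 4-fluoro-3-iodo-5-methoxybenzaldehyde F6, and 14 in excess is arylated by F6 to 4-{[2'-hydroxy-4,4',6,6'-tetramethoxy-(1,1'-biphenyl)-2-yl]oxy}-3-iodo-5-methoxybenzaldehyde F7. F7 is joined to 9 as in step 12 to give the iodo tri-aldehyde F8, Dakin oxidation as in step 13 gives the iodo triphenol F9, and methylation as in step 14 gives the iodo permethyl ester F10. Copper-catalysed coupling of F10 with 19 (CuI, picolinic acid, K3PO4, DMSO), selective for the iodide over the flanked bromide, then gives 26.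

**Step 22.** Oxidative addition into the electron-rich C–Br bond with two ortho oxygens may be slow, so that protodebromination and catalyst decay outrun the cyclisation. The fallback replaces the organometallic closure by a homolytic one; it sets out from 37 and returns at 38. KOtBu with 1,10-phenanthroline in hot mesitylene (base-promoted homolytic aromatic substitution) transfers an electron to the aryl bromide, and the C6 aryl radical adds to B5 and rearomatises. No new compound is made. Attack at B1 with loss of the ring A aryloxy group would be its own side path.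

**Step 23.** Cleavage of sixteen ethers may stall at partially methylated borate aggregates, the liberated E–F biphenol may cyclodehydrate under the acid of the quench, and the free polyphenol may oxidise during isolation. The fallback changes the cleavage to a silylative one that never exposes free phenols to acid; it sets out from 38 and returns at 39. Iodotrimethylsilane (from TMSCl and NaI) with quinoline in hot sulfolane converts the methyl ethers into the hexadecakis(trimethylsilyl) ether F11, which neutral methanolysis turns into 39.

## Further compounds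

F1 | step 3 | methyl 4-(benzyloxy)-3-hydroxy-5-methoxybenzoate | COC(=O)c1cc(O)c(OCc2ccccc2)c(OC)c1
F2 | step 3 | methyl 4-(benzyloxy)-3-(2,3-difluoro-4,6-diformylphenoxy)-5-methoxybenzoate | COC(=O)c1cc(OC)c(OCc2ccccc2)c(Oc2c(C=O)cc(C=O)c(F)c2F)c1
F3 | step 4 | methyl 4-(benzyloxy)-2-bromo-3-hydroxy-5-methoxybenzoate | COC(=O)c1cc(OC)c(OCc2ccccc2)c(O)c1Br
F4 | step 4 | methyl 4-(benzyloxy)-2-bromo-3-(2,3-difluoro-4,6-diformylphenoxy)-5-methoxybenzoate | COC(=O)c1cc(OC)c(OCc2ccccc2)c(Oc2c(C=O)cc(C=O)c(F)c2F)c1Br
F5 | step 4 | methyl 2-bromo-3-(2,3-difluoro-4,6-diformylphenoxy)-4-hydroxy-5-methoxybenzoate | COC(=O)c1cc(OC)c(O)c(Oc2c(C=O)cc(C=O)c(F)c2F)c1Br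
F6 | step 11 | 4-fluoro-3-iodo-5-methoxybenzaldehyde | COc1cc(C=O)cc(I)c1F
F7 | step 11 | 4-{[2'-hydroxy-4,4',6,6'-tetramethoxy-(1,1'-biphenyl)-2-yl]oxy}-3-iodo-5-methoxybenzaldehyde | Oc1cc(OC)cc(OC)c1-c1c(OC)cc(OC)cc1Oc1c(OC)cc(C=O)cc1I
F8 | step 11 | iodo tri-aldehyde: 23 with iodine on G6 in place of the 2,4,6-trimethoxyphenoxy group | COC(=O)c1cc(OC)c2c(c1Br)Oc1c(C=O)cc(C=O)c(Oc3cc(OC)cc(OC)c3-c3c(OC)cc(OC)cc3Oc3c(OC)cc(C=O)cc3I)c1O2
F9 | step 11 | iodo triphenol: 25 with iodine on G6 in place of the 2,4,6-trimethoxyphenoxy group | COC(=O)c1cc(OC)c2c(c1Br)Oc1c(O)cc(O)c(Oc3cc(OC)cc(OC)c3-c3c(OC)cc(OC)cc3Oc3c(OC)cc(O)cc3I)c1O2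
F10 | step 11 | iodo permethyl ester: 26 with iodine on G6 in place of the 2,4,6-trimethoxyphenoxy group | COC(=O)c1cc(OC)c2c(c1Br)Oc1c(OC)cc(OC)c(Oc3cc(OC)cc(OC)c3-c3c(OC)cc(OC)cc3Oc3c(OC)cc(OC)cc3I)c1O2
F0 | step 22 | none | none
F11 | step 23 | hexadecakis(trimethylsilyl) ether of 39 | C[Si](C)(C)Oc1cc(O[Si](C)(C)C)cc(Oc2c(O[Si](C)(C)C)cc(O[Si](C)(C)C)c3c2oc2cc(O[Si](C)(C)C)c4c(c23)Oc2c(O[Si](C)(C)C)cc(O[Si](C)(C)C)c(Oc3cc(O[Si](C)(C)C)cc(O[Si](C)(C)C)c3-c3c(O[Si](C)(C)C)cc(O[Si](C)(C)C)cc3Oc3c(O[Si](C)(C)C)cc(O[Si](C)(C)C)cc3Oc3c(O[Si](C)(C)C)cc(O[Si](C)(C)C)cc3O[Si](C)(C)C)c2O4)c1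
A1 | alternative 1 | bromo diaryl ether with preformed dioxin and benzyl ether on D5 (substrate of the furan closure) | COc1cc(OC)cc(Oc2c(OC)cc(OC)cc2Oc2cc(OC)c3c(c2Br)Oc2c(OC)cc(OC)c(OCc4ccccc4)c2O3)c1
A2 | alternative 1 | protected A–B–C–D pentacyclic core with benzyl ether on D5 | COc1cc(OC)cc(Oc2c(OC)cc(OC)c3c2oc2cc(OC)c4c(c23)Oc2c(OC)cc(OC)c(OCc5ccccc5)c2O4)c1
A3 | alternative 2 | bis(3,5-dimethoxyphenoxy)methane | COc1cc(OC)cc(OCOc2cc(OC)cc(OC)c2)c1
A4 | alternative 2 | 1,3,9,11-tetramethoxydibenzo[d,f][1,3]dioxepine | COc1cc(OC)c2c(c1)OCOc1cc(OC)cc(OC)c1-2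
A5 | alternative 3 | (cyclopentadienyl)(1,2-dichloro-3,5-dimethoxybenzene)ruthenium hexafluorophosphate | COc1cc(OC)c(Cl)c(Cl)c1.[Ru+2].c1cc[cH-]c1.F[P-](F)(F)(F)(F)F
A6 | alternative 3 | 2'-(benzyloxy)-4,4',6,6'-tetramethoxy-[1,1'-biphenyl]-2-ol | COc1cc(O)c(-c2c(OC)cc(OC)cc2OCc2ccccc2)c(OC)c1
A7 | alternative 3 | cyclopentadienyl ruthenium hexafluorophosphate complex of the protected E–F–G–H chain (benzyl ether on ring E) | COc1cc(OC)c(Oc2cc(OC)cc(OC)c2-c2c(OC)cc(OC)cc2OCc2ccccc2)c(Oc2c(OC)cc(OC)cc2OC)c1.[Ru+2].c1cc[cH-]c1.F[P-](F)(F)(F)(F)F
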